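The electrophile is the account to keep in these flasks. It stands at 0.10 M against an equal whole charge of nucleophile, and the readings give both electrophile and target as percent of its charge.

in all of them: electrophile 0.10 M

| charge | nucleophile | free base | protic impurity | remark | time |
|---|---|---|---|---|---|
| alder | 0.10 M (fed, over 2.0 h) | 0.025 M | 0.050 M | run made earlier; the fed solution adds 0.25 times the starting volume |  |
| ash | 0.10 M (fed, over 2.0 h) | 0.048 M | 0.050 M | run made earlier; the fed solution adds 0.25 times the starting volume |  |
| cedar | 0.10 M (fed, over 2.0 h) | 0.070 M | 0.050 M | run made earlier; the fed solution adds 0.25 times the starting volume |  |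
| epsilon | 0.100 M (fed, over 2.0 h) | 0.0300 M | 0.0500 M | the fed solution adds 0.25 times the starting volume | 2.0 h |
| eta | 0.100 M (fed, over 2.0 h) | 0.0450 M | 0.0500 M | the fed solution adds 0.25 times the starting volume | 2.0 h |
| delta | 0.100 M (fed, over 2.0 h) | 0.0680 M | 0.0500 M | the fed solution adds 0.25 times the starting volume | 2.0 h |

- alder (time / min: electrophile / %, target / %): 12.0: 100.6, 0; 25.0: 96.6, 2.7; 40.0: 95.0, 4.3; 50.0: 93.1, 5.3; 60.0: 87.6, 8.1
- ash (time / min: electrophile / %, target / %): 5.00: 98.9, 0.3; 15.0: 97.9, 1.2; 30.0: 96.1, 4.0; 40.0: 94.6, 4.4; 60.0: 89.6, 7.6
- cedar (time / min: electrophile / %, target / %): 5.00: 100.1, 1.4; 10.0: 98.0, 0; 15.0: 99.4, 0; 30.0: 97.3, 4.1; 60.0: 87.1, 10.0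

(standard deviation of a reading: 1 percentage point)

- charges are per starting volume, the dose included; the dosed solution carries all of it

- part of the electrophile that has reacted at the end, epsilon
- part of the electrophile that has reacted at the end, eta
- part of the electrophile that has reacted at the end, delta
- what raising the concentration of free base from its lowest to its highest value here does to the part of the electrophile that has reacted (changes below 5 percentage points count as none) (no change / it falls / it rises)

The ledger can be drawn at 60.0 min, the last reading of alder, ash and cedar alike, when half of the feed is in. Averaged over these runs, 88.1 % of the charge stands as electrophile and 8.57 % as target, so 3.33 % is booked to nothing yet read, with 1 percentage point of scatter on each reading. Alder and cedar, with free base at 0.250 and 0.700 of the electrophile charge, differ by −0.5 points in electrophile, less than that scatter, so one account serves the three runs.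

The left entry converts to 0.0550 as exposure in decades, the base-ten logarithm of the charge over the electrophile left. While free nucleophile grows in step with time, exposure grows with the square of time, which makes the end of the feed at 2.0 h worth 4.00 times the reading. That leaves 60.2 % of the electrophile. But the coupling spends nucleophile too, and at one nucleophile per electrophile reacted this reckoning books 76.2 % of the feed as unspent. Scaling the exposure by that share gives a reckoned 32.0 % reacted in epsilon, eta and delta alike.

The forecast gives 31 %, 33 % and 33 %, with the trend no change, holding that “base has no kinetic role in this range”.

The flask gives 29.4 % for epsilon, 29.4 % for eta and 29.5 % for delta, so the trend is no change, a change of 0.1 points.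

    protic impurity + free base → quenched reagent (k = 1.90 L mol⁻¹ min⁻¹)
    acid set free + free base ⇌ salt of the base, settled at all times (K = 88.0 L mol⁻¹)
    target ⇌ isomer of the product (K = 5.90, k = 0.0120 min⁻¹)
    nucleophile + acid set free ⇌ protonated nucleophile, settled at all times (K = 3000 L mol⁻¹)
    electrophile + nucleophile → acid set free + target (k = 0.130 L mol⁻¹ min⁻¹)

Delta ends with 26.5 % of its free base free and epsilon with 0.706 %, yet each keeps 41.6 % of its nucleophile free. Eta ends at 0.151 decades, 2.74 times the mean reading at 60.0 min, less than the square law's 4.00. The neighbouring flask, which is eta with 4.00 times the nucleophile, reaches 0.716 decades, 4.74 times eta's exposure.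

The earlier runs and the new flask were computed with made-up constants, and the scatter is random.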